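The route rests on cutting ring B at C8–C9 and C5–C10 (drimane numbering), the retron of an intramolecular Diels–Alder reaction once the C7=C8 alkene is written at C6=C7 and the C10 methyl is raised to a formyl group. The precursor is an acyclic trienal: an (E)-enal whose C9=C10 dienophile carries the formyl group on C10 and is tied by the C1–C4 keto chain to an (E,E)-C5–C8 diene. One catalytic enantioselective cycloaddition should close rings A and B and set C5, C9 and quaternary C10; the trans ring fusion and the C9/C10 trans relation follow from the endo-bound formyl group. Formyl reduction, a hydroxyl-directed alkene shift and etherification with isofraxidin finish the synthesis.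

Key step: step 5

Numbering remark: drimane numbering is used for all decalin and pre-decalin atoms (ring A = C1, C2, C3, C4, C5, C10 with C3 the ketone carbon and C4 the CMe2 carbon; ring B = C5, C6, C7, C8, C9, C10; C11 = the OCH2 carbon on C9); α is the face of H5, β the face of the C10 substituent.

Assumption: the (S) antipode of the oxazaborolidinium catalyst is taken to be the one that exposes the enal face leading to 9; both antipodes are commercial, and the sense of induction is to be confirmed on the first run.

Step 1
Reactants: 1 tetrahydro-2H-pyran-2-ol; 2 prenyl bromide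
Product: 3 rac-6,6-dimethyloct-7-ene-1,5-diol
Conditions: In powder, THF/H2O (1:1), 23 °C
Reagents that add atoms: prenyl bromide, CC(C)=CCBr
Why: Barbier-type allylation in water, in which the open 5-hydroxypentanal form of the lactol should be attacked by the γ-carbon of the allylindium reagent through a six-membered cyclic transition state to give the α,α-dimethyl homoallylic (reverse-prenylated) alcohol; the new carbinol centre forms as a racemate and is erased in step 3.

Step 2
Reactants: 3 rac-6,6-dimethyloct-7-ene-1,5-diol; 4 (E)-prop-1-enylboronic acid pinacol ester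
Product: 5 rac-(7E,9E)-6,6-dimethylundeca-7,9-diene-1,5-diol
Conditions: Pd(OAc)2 (10 mol %), 1,2-bis(phenylsulfinyl)ethane (10 mol %), 1,4-benzoquinone (2 equiv), AcOH, 1,4-dioxane, 23 °C
Reagents that add atoms: (E)-prop-1-enylboronic acid pinacol ester, C/C=C/B1OC(C)(C)C(C)(C)O1
Why: oxidative Heck reaction, in which the propenyl group passes from boron to divalent palladium, adds to the terminal carbon C6 of the alkene, and β-hydride elimination, possible only away from the quaternary C4, should give the (E,E)-diene with retention of the propenyl geometry and no new stereocentre.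

Step 3
Reactants: 5 rac-(7E,9E)-6,6-dimethylundeca-7,9-diene-1,5-diol
Product: 6 (7E,9E)-6,6-dimethyl-5-oxoundeca-7,9-dienal
Conditions: (COCl)2, DMSO, CH2Cl2, −78 °C; then Et3N, −78 → 0 °C
Reagents that add atoms: none
Why: Swern oxidation, chosen because both hydroxyls are turned into alkoxysulfonium salts before the base is added, so that aldehyde and ketone should be released together and the hydroxy aldehyde, which would close to a lactol and over-oxidize to a lactone, never accumulates; the racemic carbinol centre disappears.

Step 4
Reactants: 6 (7E,9E)-6,6-dimethyl-5-oxoundeca-7,9-dienal; 7 2-[(tert-butyldimethylsilyl)oxy]acetaldehyde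
Product: 8 (2E,7E,9E)-2-{2-[(tert-butyldimethylsilyl)oxy]ethylidene}-6,6-dimethyl-5-oxoundeca-7,9-dienal
Conditions: pyrrolidine (20 mol %), PhCO2H (20 mol %), 7 (3 equiv), CH2Cl2, 0 → 23 °C, slow addition of 6
Reagents that add atoms: 2-[(tert-butyldimethylsilyl)oxy]acetaldehyde, O=CCO[Si](C)(C)C(C)(C)C
Why: amine-catalysed cross-aldol condensation, in which the enamine of the aldehyde group of 6 (the hindered ketone does not condense) should add to the more electrophilic α-silyloxy aldehyde kept in excess, and dehydration should give the conjugated enal in its thermodynamically preferred (E) geometry (formyl trans to CH2OTBS) without forming a stereocentre.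

Step 5
Reactants: 8 (2E,7E,9E)-2-{2-[(tert-butyldimethylsilyl)oxy]ethylidene}-6,6-dimethyl-5-oxoundeca-7,9-dienal
Product: 9 (5R,8S,9R,10R)-9α-{[(tert-butyldimethylsilyl)oxy]methyl}-4,4,8β-trimethyl-3-oxo-5α-H-octal-6-ene-10β-carbaldehyde
Conditions: (S)-3,3-diphenyl-1-(o-tolyl)tetrahydro-1H,3H-pyrrolo[1,2-c][1,3,2]oxazaborole (20 mol %), Tf2NH (20 mol %), CH2Cl2, −78 → −20 °C
Reagents that add atoms: none
Why: The triflimide-protonated oxazaborolidine binds the formyl oxygen of 8 and lowers the LUMO of the C9=C10 enal, which should then undergo a concerted, asynchronous normal-demand [4+2] cycloaddition with the tethered C5–C8 diene, the C8–C9 bond being more advanced than the hindered C5–C10 bond; the closest known reaction type is the oxazaborolidinium-catalysed enantioselective intramolecular Diels–Alder reaction of 2-substituted trienals. Ring B closes as the six-membered ring of the [4+2] itself (both new bonds), and ring A closes through the C5–C10 bond as the fused six-membered tether ring of a type 1 intramolecular cycloaddition via a chair-like anti tether, helped by the gem-dimethyl group at C4. The trans ring fusion (H5 α, formyl on C10 β) follows from the endo position of the Lewis-acid-bound formyl group, which places the geminal tether exo; C9 (H β, CH2OTBS α) follows from suprafacial addition to the (E)-alkene, whose CH2OTBS is cis to the tether; C8 (methyl β) follows from the (E)-C7=C8 geometry and is erased in step 8. The absolute configuration is set by the catalyst, which shields one face of the s-trans enal held by B–O coordination and a formyl C–H···O contact. The step needs endo/anti over exo/syn selectivity and activation of the enal without interference from the ketone: the endo preference of the coordinated formyl and the exo preference of the bulky CH2OTBS act in the same direction, and the C3 ketone, flanked by the quaternary C4, is the poorer Lewis base.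

Step 6
Reactants: 9 (5R,8S,9R,10R)-9α-{[(tert-butyldimethylsilyl)oxy]methyl}-4,4,8β-trimethyl-3-oxo-5α-H-octal-6-ene-10β-carbaldehyde
Product: 11 (5R,8S,9R,10S)-9α-{[(tert-butyldimethylsilyl)oxy]methyl}-4,4,8β,10β-tetramethyl-5α-H-octal-6-en-3-one, via N-silyl hydrazone 10 (not isolated)
Conditions: TBSNHNHTBS (1.2 equiv), Sc(OTf)3 (1 mol %), CH2Cl2, 23 → 40 °C; then KOtBu, tBuOH, DMSO, 23 °C
Reagents that add atoms: none
Why: Wolff–Kishner reduction in its low-temperature N-silyl hydrazone form, in which the scandium-catalysed condensation of the bis-silyl hydrazine should take place at the aldehyde and not at the hindered C3 ketone at this temperature, after which tert-butoxide desilylates the hydrazone and its diazene anion loses N2 to leave the C10 methyl group without touching any stereocentre.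

Step 7
Reactants: 11 (5R,8S,9R,10S)-9α-{[(tert-butyldimethylsilyl)oxy]methyl}-4,4,8β,10β-tetramethyl-5α-H-octal-6-en-3-one
Product: 12 (5R,8S,9R,10S)-9α-(hydroxymethyl)-4,4,8β,10β-tetramethyl-5α-H-octal-6-en-3-one
Conditions: TBAF, THF, 0 → 23 °C
Reagents that add atoms: none
Why: fluoride-induced desilylation of the primary silyl ether, driven by Si–F bond formation, should free the C11 hydroxyl without affecting the ketone, the alkene or any stereocentre.

Step 8
Reactants: 12 (5R,8S,9R,10S)-9α-(hydroxymethyl)-4,4,8β,10β-tetramethyl-5α-H-octal-6-en-3-one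
Product: 13 (4aS,5R,8aR)-5-(hydroxymethyl)-1,1,4a,6-tetramethyl-3,4,4a,5,8,8a-hexahydronaphthalen-2(1H)-one
Conditions: [Ir(cod)(PCy3)(py)]PF6 (5 mol %), briefly activated with H2 then purged with Ar, CH2Cl2, 23 °C
Reagents that add atoms: none
Why: hydroxyl-directed alkene isomerization by an iridium hydride (insertion, then β-hydride elimination), in which the axial C11 hydroxyl on the α face should bind the cationic metal and deliver it to C7 on that face, H8 (also α) is then lost to give the more stable trisubstituted C7=C8 alkene, and further migration is disfavoured because it would place iridium on the tertiary C8; the C8 stereocentre is erased and C5, C9 and C10 are untouched.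

Step 9
Reactants: 13 (4aS,5R,8aR)-5-(hydroxymethyl)-1,1,4a,6-tetramethyl-3,4,4a,5,8,8a-hexahydronaphthalen-2(1H)-one; 14 isofraxidin
Product: 15 6,8-dimethoxy-7-{[(1R,4aR,8aS)-2,5,5,8a-tetramethyl-6-oxo-1,4,4a,5,6,7,8,8a-octahydronaphthalen-1-yl]methoxy}-2H-chromen-2-one
Conditions: PPh3, DIAD, toluene, 0 → 60 °C
Reagents that add atoms: isofraxidin, COc1cc2ccc(=O)oc2c(OC)c1O
Why: Mitsunobu etherification, in which the acidic 7-hydroxycoumarin should displace the oxyphosphonium group at the primary C11 in an SN2 step that leaves the C9 stereocentre, the ketone and the alkene untouched.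

Compound list
1 | tetrahydro-2H-pyran-2-ol (cyclic hemiacetal of 5-hydroxypentanal) | OC1CCCCO1 | starting material
2 | prenyl bromide (1-bromo-3-methylbut-2-ene) | CC(C)=CCBr | starting material
3 | rac-6,6-dimethyloct-7-ene-1,5-diol | OCCCCC(O)C(C)(C)C=C | intermediate
4 | (E)-prop-1-enylboronic acid pinacol ester | C/C=C/B1OC(C)(C)C(C)(C)O1 | starting material
5 | rac-(7E,9E)-6,6-dimethylundeca-7,9-diene-1,5-diol | OCCCCC(O)C(C)(C)/C=C/C=C/C | intermediate
6 | (7E,9E)-6,6-dimethyl-5-oxoundeca-7,9-dienal | O=CCCCC(=O)C(C)(C)/C=C/C=C/C | intermediate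
7 | 2-[(tert-butyldimethylsilyl)oxy]acetaldehyde | O=CCO[Si](C)(C)C(C)(C)C | starting material
8 | (2E,7E,9E)-2-{2-[(tert-butyldimethylsilyl)oxy]ethylidene}-6,6-dimethyl-5-oxoundeca-7,9-dienal (formyl on C10, CH2OTBS on C9 trans to formyl) | O=C/C(CCC(=O)C(C)(C)/C=C/C=C/C)=C/CO[Si](C)(C)C(C)(C)C | intermediate
9 | (5R,8S,9R,10R)-9α-{[(tert-butyldimethylsilyl)oxy]methyl}-4,4,8β-trimethyl-3-oxo-5α-H-octal-6-ene-10β-carbaldehyde (trans-fused, drimane numbering) | O=C[C@]12CCC(=O)C(C)(C)[C@@H]1C=C[C@H](C)[C@H]2CO[Si](C)(C)C(C)(C)C | intermediate
10 | (E)-N-(tert-butyldimethylsilyl)hydrazone of 9 | CC(C)(C)[Si](C)(C)N/N=C/[C@]12CCC(=O)C(C)(C)[C@@H]1C=C[C@H](C)[C@H]2CO[Si](C)(C)C(C)(C)C | intermediate (not isolated)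
11 | (5R,8S,9R,10S)-9α-{[(tert-butyldimethylsilyl)oxy]methyl}-4,4,8β,10β-tetramethyl-5α-H-octal-6-en-3-one | C[C@]12CCC(=O)C(C)(C)[C@@H]1C=C[C@H](C)[C@H]2CO[Si](C)(C)C(C)(C)C | intermediate
12 | (5R,8S,9R,10S)-9α-(hydroxymethyl)-4,4,8β,10β-tetramethyl-5α-H-octal-6-en-3-one | C[C@]12CCC(=O)C(C)(C)[C@@H]1C=C[C@H](C)[C@H]2CO | intermediate
13 | (4aS,5R,8aR)-5-(hydroxymethyl)-1,1,4a,6-tetramethyl-3,4,4a,5,8,8a-hexahydronaphthalen-2(1H)-one (C7=C8 alkene, CH2OH on C9 α) | C[C@]12CCC(=O)C(C)(C)[C@@H]1CC=C(C)[C@H]2CO | intermediate
14 | isofraxidin (7-hydroxy-6,8-dimethoxy-2H-chromen-2-one) | COc1cc2ccc(=O)oc2c(OC)c1O | starting material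
15 | 6,8-dimethoxy-7-{[(1R,4aR,8aS)-2,5,5,8a-tetramethyl-6-oxo-1,4,4a,5,6,7,8,8a-octahydronaphthalen-1-yl]methoxy}-2H-chromen-2-one | COc1cc2ccc(=O)oc2c(OC)c1OC[C@@H]1C(C)=CC[C@H]2C(C)(C)C(=O)CC[C@]12C | target

Total step count: 9. Longest linear sequence: 9 steps (1 → 15); compounds 2, 4, 7 and 14 enter as purchased reagents.

Steps most likely to fail

Step 5. The catalyst may discriminate poorly between the two enal faces, or be held back by the ketone, and closure of the crowded C5–C10 bond may be slow. The fallback sets out from 8 and gives up catalytic enantiocontrol: stoichiometric Me2AlCl in CH2Cl2 at −78 → −20 °C should drive the same endo cycloaddition to the racemic adduct F1, whose enantiomers are separated by preparative chromatography on a chiral stationary phase. The route is rejoined at 9.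

Step 8. The iridium hydride may fail to turn over, may walk toward C5 instead of C8, or may saturate part of the alkene. The fallback sets out from 11 and replaces hydroxyl-directed, kinetically controlled delivery by thermodynamic equilibration on the silyl ether: RhCl3·3H2O in ethanol at reflux should move the alkene to the more stable trisubstituted position, giving the C7=C8 silyl ether F2 after removal of any C5=C6 isomer on AgNO3-impregnated silica. Desilylation with TBAF rejoins the route at 13.

Step 4. Self-condensation of either aldehyde and incomplete dehydration may erode the one-pot condensation. The fallback sets out from 6 and 7 and separates bond formation from elimination: L-proline-catalysed cross-aldol addition (DMF, 4 °C, slow addition of 6 to excess 7) should give the β-hydroxy aldehyde F3 as a diastereomer mixture, which is converted with MsCl and Et3N into the mesylate F4 and eliminated with DBU. The route is rejoined at 8.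

Further compounds
F1 | step 5 | racemic 9 (both enantiomers of the trans-fused cycloadduct) | O=C[C@]12CCC(=O)C(C)(C)[C@@H]1C=C[C@H](C)[C@H]2CO[Si](C)(C)C(C)(C)C.O=C[C@@]12CCC(=O)C(C)(C)[C@H]1C=C[C@@H](C)[C@@H]2CO[Si](C)(C)C(C)(C)C
F2 | step 8 | (5R,9R,10S)-9α-{[(tert-butyldimethylsilyl)oxy]methyl}-4,4,8,10β-tetramethyl-5α-H-octal-7-en-3-one | C[C@]12CCC(=O)C(C)(C)[C@@H]1CC=C(C)[C@H]2CO[Si](C)(C)C(C)(C)C
F3 | step 4 | (7E,9E)-2-{2-[(tert-butyldimethylsilyl)oxy]-1-hydroxyethyl}-6,6-dimethyl-5-oxoundeca-7,9-dienal (diastereomer mixture) | O=CC(CCC(=O)C(C)(C)/C=C/C=C/C)C(O)CO[Si](C)(C)C(C)(C)C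
F4 | step 4 | methanesulfonate of F3 | O=CC(CCC(=O)C(C)(C)/C=C/C=C/C)C(OS(C)(=O)=O)CO[Si](C)(C)C(C)(C)C
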